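Ring B carries the chain at C1', oxygen at C3' and C5', and hydrogen at C2', C4' and C6'. This 3-oxy-5-alkylphenol pattern is what a 3-alkylcyclobutenone and an oxyacetylene give on heating, so the resorcinol ring is made from open chains. One thermal cascade forms C3'–C4' and C5'–C6', closes ring B and leaves one oxygen free and the other silylated. The precursor is a cyclobut-2-enone whose C3 holds the undecyl chain, with the (S)-carbinol as its TBS ether. Ring A has the same skeleton plus a carboxyl, so the benzannulation product is divided: one part becomes the alcohol, the other the salicylic acid, and a Mitsunobu esterification with inversion joins them.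

Key step: step 7

Remark: in ring B, C3' is the carbon that comes from the cyclobutenone carbonyl (free OH in 19) and C5' is the silyloxy carbon that comes from the alkyne; (S)-2-propyloxirane is taken as purchased in enantiopure form, and (triisopropylsilyloxy)ethyne is not assumed to be purchasable and is made in step 6.

**Route**

Step 1
Reactants: 1 (S)-2-propyloxirane; 2 oct-1-yne
Product: 4 (S)-tridec-6-yn-4-ol, via oct-1-ynyllithium 3 (not isolated)
Conditions: n-BuLi, THF, −78 °C; then 1, DMPU, −78 °C → rt; aq. NH4Cl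
Reagents that add atoms: none
Why: SN2 opening of a terminal epoxide by a lithium acetylide takes place at the unhindered CH2, so the C–O stereocenter is not touched and remains (S).

Step 2
Reactants: 4 (S)-tridec-6-yn-4-ol
Product: 5 (S)-tridec-12-yn-4-ol
Conditions: KH, H2N(CH2)3NH2, 0 °C → rt; then H2O
Reagents that add atoms: none
Why: In the alkyne zipper reaction the potassium amide moves the triple bond through propargyl/allenyl anions until it is trapped as the terminal acetylide; the alkoxide blocks migration past C4, and the carbinol carbon is never deprotonated, so it keeps its configuration.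

Step 3
Reactants: 5 (S)-tridec-12-yn-4-ol
Product: 6 (S)-tert-butyldimethyl(tridec-12-yn-4-yloxy)silane
Conditions: TBSCl, imidazole, DMF, rt
Reagents that add atoms: tert-butyldimethylsilyl chloride, CC(C)(C)[Si](C)(C)Cl
Why: Imidazole-promoted O-silylation of a secondary alcohol masks the hydroxyl, which would otherwise add to the ketenes of steps 4 and 7.

Step 4
Reactants: 6 (S)-tert-butyldimethyl(tridec-12-yn-4-yloxy)silane; 7 trichloroacetyl chloride
Product: 9 (S)-3-[8-(tert-butyldimethylsilyloxy)undecyl]-4,4-dichlorocyclobut-2-en-1-one, via dichloroketene 8 (not isolated)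
Conditions: Zn–Cu couple, Et2O/DME, rt
Reagents that add atoms: none
Why: In the [2+2] cycloaddition of dichloroketene (from zinc dechlorination of 7) with a terminal alkyne, the terminal alkyne carbon bonds to the ketene carbonyl carbon, giving the 3-alkyl-4,4-dichloro isomer; DME ties up ZnCl2 so the silyl ether survives.

Step 5
Reactants: 9 (S)-3-[8-(tert-butyldimethylsilyloxy)undecyl]-4,4-dichlorocyclobut-2-en-1-one
Product: 10 (S)-3-[8-(tert-butyldimethylsilyloxy)undecyl]cyclobut-2-en-1-one
Conditions: Zn, AcOH, TMEDA, EtOH, 0 °C → rt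
Reagents that add atoms: none
Why: Zinc reductively dechlorinates the α,α-dichloro ketone, and the buffered proton source (AcOH/TMEDA) is mild enough for the strained enone and the silyl ether.

Step 6
Reactants: 11 acetylene
Product: 14 (triisopropylsilyloxy)ethyne, via lithium acetylide 12 (not isolated), via lithium ethynolate 13 (not isolated)
Conditions: n-BuLi, THF, −78 °C; t-BuOOLi (t-BuOOH + n-BuLi), −78 → −30 °C; TIPSOTf, −78 → 0 °C
Reagents that add atoms: tert-butyl hydroperoxide, CC(C)(C)OO; triisopropylsilyl trifluoromethanesulfonate, CC(C)[Si](OS(=O)(=O)C(F)(F)F)(C(C)C)C(C)C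
Why: The lithium acetylide attacks the electrophilic oxygen of lithium tert-butyl peroxide to give the ynolate (the general terminal alkyne to siloxyalkyne sequence), and the hard, bulky silyl triflate should silylate it on oxygen; the mixture is kept cold so that monolithium acetylide does not disproportionate.

Step 7
Reactants: 10 (S)-3-[8-(tert-butyldimethylsilyloxy)undecyl]cyclobut-2-en-1-one; 14 (triisopropylsilyloxy)ethyne
Product: 19 (S)-3-[8-(tert-butyldimethylsilyloxy)undecyl]-5-(triisopropylsilyloxy)phenol, via vinylketene 15 (not isolated), via 4-vinylcyclobutenone 16 (not isolated), via dienylketene 17 (not isolated), via cyclohexa-2,4-dienone 18 (not isolated)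
Conditions: toluene, 80 °C then 110 °C, sealed tube, 14 in excess
Reagents that add atoms: none
Why: In this Danheiser benzannulation, 10 opens thermally (four-electron electrocyclic ring opening) to vinylketene 15, which adds across the triple bond of 14 in a [2+2] cycloaddition to give 4-vinylcyclobutenone 16, and a second four-electron opening gives dienylketene 17. Ring B then closes by a six-electron disrotatory electrocyclization between the ketene carbon and the terminal CH2 of 17 (re-forming C2'–C3'), and cyclohexadienone 18 tautomerizes to the phenol. The closest known reaction type is the thermal annulation of 3-alkylcyclobutenones with alkoxy- and trialkylsilyloxyalkynes. No stereocenter is created in 19 (the sp3 ring carbon of 16 is lost on opening), and the remote (S)-carbinol, masked as its silyl ether, is exposed only to neutral heating. The selectivity needed is the orientation of the ketene–alkyne cycloaddition, and the polarization of 14 secures it: its nucleophilic CH carbon bonds to the electrophilic ketene carbon (C3'–C4') and its silyloxy carbon to the former C2 of 10 (C5'–C6'), so OTIPS ends up meta to both OH and chain. An excess of 14 should keep 15 from being captured by the phenol 19.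

Step 8
Reactants: 19 (S)-3-[8-(tert-butyldimethylsilyloxy)undecyl]-5-(triisopropylsilyloxy)phenol
Product: 20 (S)-1-[8-(tert-butyldimethylsilyloxy)undecyl]-3,5-bis(triisopropylsilyloxy)benzene
Conditions: TIPSCl, imidazole, DMF, rt
Reagents that add atoms: triisopropylsilyl chloride, CC(C)[Si](Cl)(C(C)C)C(C)C
Why: O-silylation of the remaining phenol removes the only other acidic nucleophile from the alcohol partner of the Mitsunobu step.

Step 9
Reactants: 20 (S)-1-[8-(tert-butyldimethylsilyloxy)undecyl]-3,5-bis(triisopropylsilyloxy)benzene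
Product: 21 (S)-11-[3,5-bis(triisopropylsilyloxy)phenyl]undecan-4-ol
Conditions: CSA (cat.), MeOH/CH2Cl2, rt
Reagents that add atoms: none
Why: Acid-catalysed methanolysis cleaves the alkyl TBS ether much faster than the hindered aryl TIPS ethers, whose phenolic oxygen is weakly basic; no bond to the stereocenter is broken, so it remains (S).

Step 10
Reactants: 19 (S)-3-[8-(tert-butyldimethylsilyloxy)undecyl]-5-(triisopropylsilyloxy)phenol
Product: 23 (S)-2-[8-(tert-butyldimethylsilyloxy)undecyl]-6-hydroxy-4-(triisopropylsilyloxy)benzaldehyde, via salicyl alcohol 22 (not isolated)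
Conditions: MgCl2, Et3N, (CH2O)n, THF, reflux; aq. HCl
Reagents that add atoms: paraformaldehyde (as formaldehyde), C=O
Why: In the magnesium-mediated ortho-formylation (Casnati–Skattebøl) the magnesium phenoxide delivers formaldehyde only to a carbon ortho to the free hydroxyl; of the two such carbons, the one next to the chain is para to the silyloxy group and not screened by the triisopropylsilyl group, and a second formaldehyde oxidizes the benzylic alkoxide 22 by hydride transfer.

Step 11
Reactants: 23 (S)-2-[8-(tert-butyldimethylsilyloxy)undecyl]-6-hydroxy-4-(triisopropylsilyloxy)benzaldehyde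
Product: 24 (S)-2-[8-(tert-butyldimethylsilyloxy)undecyl]-6-hydroxy-4-(triisopropylsilyloxy)benzoic acid
Conditions: NaClO2, NaH2PO4, 2-methyl-2-butene, t-BuOH/THF/H2O, 0 °C → rt
Reagents that add atoms: sodium chlorite, [Na+].[O-]Cl=O
Why: In the Pinnick oxidation chlorous acid converts the aldehyde to the acid at buffered pH without harming the silyl ethers, and the excess alkene scavenges hypochlorous acid before it can chlorinate the electron-rich ring.

Step 12
Reactants: 21 (S)-11-[3,5-bis(triisopropylsilyloxy)phenyl]undecan-4-ol; 24 (S)-2-[8-(tert-butyldimethylsilyloxy)undecyl]-6-hydroxy-4-(triisopropylsilyloxy)benzoic acid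
Product: 25 (R)-11-[3,5-bis(triisopropylsilyloxy)phenyl]undecan-4-yl 2-[(S)-8-(tert-butyldimethylsilyloxy)undecyl]-6-hydroxy-4-(triisopropylsilyloxy)benzoate
Conditions: PPh3, DIAD, toluene, 0 °C → rt
Reagents that add atoms: none
Why: In the Mitsunobu esterification the carboxylate of 24 displaces the alkoxyphosphonium ion of 21 in an SN2 reaction, inverting C4 of 21 from (S) to (R); the ortho-hydroxyl of 24 is held in a hydrogen bond to the carboxyl and all other hydroxyls are silylated, so only the acid reacts.

Step 13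
Reactants: 25 (R)-11-[3,5-bis(triisopropylsilyloxy)phenyl]undecan-4-yl 2-[(S)-8-(tert-butyldimethylsilyloxy)undecyl]-6-hydroxy-4-(triisopropylsilyloxy)benzoate
Product: 26 (R)-11-(3,5-dihydroxyphenyl)undecan-4-yl 2,4-dihydroxy-6-[(S)-8-hydroxyundecyl]benzoate (CNP0263107.2)
Conditions: TBAF, AcOH, THF, 0 °C → rt
Reagents that add atoms: none
Why: Fluoride-mediated global desilylation cleaves the three aryl Si–O bonds and the alkyl Si–O bond, while the acetic acid buffer keeps the hindered salicylate ester and both carbinol centers untouched.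

**Compound list**

1 | (S)-2-propyloxirane | CCC[C@H]1CO1 | starting material
2 | oct-1-yne | C#CCCCCCC | starting material
3 | oct-1-ynyllithium | [Li]C#CCCCCCC | intermediate (not isolated)
4 | (S)-tridec-6-yn-4-ol | CCC[C@H](O)CC#CCCCCCC | intermediate
5 | (S)-tridec-12-yn-4-ol | CCC[C@H](O)CCCCCCCC#C | intermediate
6 | (S)-tert-butyldimethyl(tridec-12-yn-4-yloxy)silane | CCC[C@H](O[Si](C)(C)C(C)(C)C)CCCCCCCC#C | intermediate
7 | trichloroacetyl chloride | ClC(=O)C(Cl)(Cl)Cl | starting material
8 | dichloroketene | O=C=C(Cl)Cl | intermediate (not isolated)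
9 | (S)-3-[8-(tert-butyldimethylsilyloxy)undecyl]-4,4-dichlorocyclobut-2-en-1-one | CCC[C@H](O[Si](C)(C)C(C)(C)C)CCCCCCCC1=CC(=O)C1(Cl)Cl | intermediate
10 | (S)-3-[8-(tert-butyldimethylsilyloxy)undecyl]cyclobut-2-en-1-one | CCC[C@H](O[Si](C)(C)C(C)(C)C)CCCCCCCC1=CC(=O)C1 | intermediate
11 | acetylene | C#C | starting material
12 | lithium acetylide (HC≡CLi) | [Li]C#C | intermediate (not isolated)
13 | lithium ethynolate (HC≡COLi) | [Li]OC#C | intermediate (not isolated)
14 | (triisopropylsilyloxy)ethyne | C#CO[Si](C(C)C)(C(C)C)C(C)C | intermediate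
15 | (S)-11-(tert-butyldimethylsilyloxy)-3-methylidenetetradec-1-en-1-one (vinylketene) | CCC[C@H](O[Si](C)(C)C(C)(C)C)CCCCCCCC(=C)C=C=O | intermediate (not isolated)
16 | 4-[(S)-10-(tert-butyldimethylsilyloxy)tridec-1-en-2-yl]-3-(triisopropylsilyloxy)cyclobut-2-en-1-one (ring C4 unassigned, transient) | CCC[C@H](O[Si](C)(C)C(C)(C)C)CCCCCCCC(=C)C1C(=O)C=C1O[Si](C(C)C)(C(C)C)C(C)C | intermediate (not isolated)
17 | (S)-13-(tert-butyldimethylsilyloxy)-5-methylidene-3-(triisopropylsilyloxy)hexadeca-1,3-dien-1-one (dienylketene) | CCC[C@H](O[Si](C)(C)C(C)(C)C)CCCCCCCC(=C)C=C(O[Si](C(C)C)(C(C)C)C(C)C)C=C=O | intermediate (not isolated)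
18 | (S)-5-[8-(tert-butyldimethylsilyloxy)undecyl]-3-(triisopropylsilyloxy)cyclohexa-2,4-dien-1-one | CCC[C@H](O[Si](C)(C)C(C)(C)C)CCCCCCCC1=CC(O[Si](C(C)C)(C(C)C)C(C)C)=CC(=O)C1 | intermediate (not isolated)
19 | (S)-3-[8-(tert-butyldimethylsilyloxy)undecyl]-5-(triisopropylsilyloxy)phenol | CCC[C@H](O[Si](C)(C)C(C)(C)C)CCCCCCCc1cc(O)cc(O[Si](C(C)C)(C(C)C)C(C)C)c1 | intermediate
20 | (S)-1-[8-(tert-butyldimethylsilyloxy)undecyl]-3,5-bis(triisopropylsilyloxy)benzene | CCC[C@H](O[Si](C)(C)C(C)(C)C)CCCCCCCc1cc(O[Si](C(C)C)(C(C)C)C(C)C)cc(O[Si](C(C)C)(C(C)C)C(C)C)c1 | intermediate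
21 | (S)-11-[3,5-bis(triisopropylsilyloxy)phenyl]undecan-4-ol | CCC[C@H](O)CCCCCCCc1cc(O[Si](C(C)C)(C(C)C)C(C)C)cc(O[Si](C(C)C)(C(C)C)C(C)C)c1 | intermediate
22 | (S)-3-[8-(tert-butyldimethylsilyloxy)undecyl]-2-(hydroxymethyl)-5-(triisopropylsilyloxy)phenol (present as its magnesium salt) | CCC[C@H](O[Si](C)(C)C(C)(C)C)CCCCCCCc1cc(O[Si](C(C)C)(C(C)C)C(C)C)cc(O)c1CO | intermediate (not isolated)
23 | (S)-2-[8-(tert-butyldimethylsilyloxy)undecyl]-6-hydroxy-4-(triisopropylsilyloxy)benzaldehyde | CCC[C@H](O[Si](C)(C)C(C)(C)C)CCCCCCCc1cc(O[Si](C(C)C)(C(C)C)C(C)C)cc(O)c1C=O | intermediate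
24 | (S)-2-[8-(tert-butyldimethylsilyloxy)undecyl]-6-hydroxy-4-(triisopropylsilyloxy)benzoic acid | CCC[C@H](O[Si](C)(C)C(C)(C)C)CCCCCCCc1cc(O[Si](C(C)C)(C(C)C)C(C)C)cc(O)c1C(=O)O | intermediate
25 | (R)-11-[3,5-bis(triisopropylsilyloxy)phenyl]undecan-4-yl 2-[(S)-8-(tert-butyldimethylsilyloxy)undecyl]-6-hydroxy-4-(triisopropylsilyloxy)benzoate | CCC[C@H](O[Si](C)(C)C(C)(C)C)CCCCCCCc1cc(O[Si](C(C)C)(C(C)C)C(C)C)cc(O)c1C(=O)O[C@H](CCC)CCCCCCCc1cc(O[Si](C(C)C)(C(C)C)C(C)C)cc(O[Si](C(C)C)(C(C)C)C(C)C)c1 | intermediate
26 | (R)-11-(3,5-dihydroxyphenyl)undecan-4-yl 2,4-dihydroxy-6-[(S)-8-hydroxyundecyl]benzoate | CCC[C@H](O)CCCCCCCc1cc(O)cc(O)c1C(=O)O[C@H](CCC)CCCCCCCc1cc(O)cc(O)c1 | target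

**Step count**

Total: 13 steps. Longest linear sequence: 10 steps (1, 2, 3, 4, 5, 7, 10, 11, 12, 13; the branch through 8 and 9 is equally long).

**Steps most likely to fail**

Step 7. The vinylketene from 10 may dimerize or be captured by the phenolic product, or 14 may rearrange to a silylketene before it adds; the unsubstituted siloxyethyne is a sparsely documented partner. The fallback sets out from 1 and comes back at 19, taking ring B from a purchased arene and joining it to the chain by a B-alkyl Suzuki–Miyaura coupling. 6-Bromohex-1-ene and Mg give hex-5-enylmagnesium bromide F1, which opens 1 at CH2 (CuBr·SMe2 cat., THF, −30 °C) to (S)-undec-10-en-4-ol F2. TBSCl/imidazole gives (S)-tert-butyldimethyl(undec-10-en-4-yloxy)silane F3, and 9-BBN-H hydroborates its terminal alkene to the B-alkyl-9-borabicyclononane F4. 5-Bromoresorcinol is monosilylated (TIPSCl, one equivalent, imidazole) to 3-bromo-5-(triisopropylsilyloxy)phenol F5. Coupling of F4 with F5 (Pd(dppf)Cl2, K3PO4, THF/H2O, 60 °C) should give 19.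

Step 6. Monolithium acetylide may disproportionate to Li2C2 before it is oxidized, and the unhindered ynolate may be silylated on carbon to a silylketene instead of on oxygen. The fallback replaces the source of the ynolate: it sets out from purchased ethyl formate and dibromomethane (which take the place of 11, so no numbered compound precedes it) and comes back at 13. It follows the ester-to-ynolate sequence of the Kowalski ester homologation. Dibromomethane and LiTMP (THF, −78 °C) give dibromomethyllithium F6, which adds to ethyl formate; loss of ethoxide and deprotonation give lithium 2,2-dibromoethen-1-olate F7. n-BuLi exchanges one bromine to the carbenoid lithium 2-bromo-2-lithioethen-1-olate F8, which on warming loses LiBr with a 1,2-shift to give 13. Silylation with TIPSOTf as in step 6 then gives 14.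

Step 10. Formylation may occur at the other ortho carbon, between the hydroxyl and the silyloxy group, which would lead to the 2,6-dioxygenated acid, or the reaction may stall at the benzylic alcohol. The fallback sets out from 20 and comes back at 26; it introduces the carboxyl by halogen–metal exchange on the bis(silyl ether), where the two ring carbons flanking the chain are equivalent and the third is buried between two triisopropylsilyloxy groups. NBS (MeCN, 0 °C) should brominate 20 next to the chain to give (S)-2-bromo-1-[8-(tert-butyldimethylsilyloxy)undecyl]-3,5-bis(triisopropylsilyloxy)benzene F9. t-BuLi (Et2O, −78 °C) gives the aryllithium F10, which is quenched at once with CO2, before any silyl shift from oxygen to carbon, to give (S)-2-[8-(tert-butyldimethylsilyloxy)undecyl]-4,6-bis(triisopropylsilyloxy)benzoic acid F11. Mitsunobu coupling of F11 with 21 (PPh3, DIAD) gives the fully silylated ester F12 with inversion, and TBAF/AcOH removes its five silyl groups to give 26.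

**Further compounds**

F1 | step 7 | hex-5-enylmagnesium bromide | C=CCCCC[Mg]Br
F2 | step 7 | (S)-undec-10-en-4-ol | CCC[C@H](O)CCCCCC=C
F3 | step 7 | (S)-tert-butyldimethyl(undec-10-en-4-yloxy)silane | CCC[C@H](O[Si](C)(C)C(C)(C)C)CCCCCC=C
F4 | step 7 | (S)-9-[8-(tert-butyldimethylsilyloxy)undecyl]-9-borabicyclo[3.3.1]nonane | CCC[C@H](O[Si](C)(C)C(C)(C)C)CCCCCCCB1C2CCCC1CCC2
F5 | step 7 | 3-bromo-5-(triisopropylsilyloxy)phenol | Oc1cc(Br)cc(O[Si](C(C)C)(C(C)C)C(C)C)c1
F6 | step 6 | dibromomethyllithium | [Li]C(Br)Br
F7 | step 6 | lithium 2,2-dibromoethen-1-olate | [Li]OC=C(Br)Br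
F8 | step 6 | lithium 2-bromo-2-lithioethen-1-olate | [Li]OC=C([Li])Br
F9 | step 10 | (S)-2-bromo-1-[8-(tert-butyldimethylsilyloxy)undecyl]-3,5-bis(triisopropylsilyloxy)benzene | CCC[C@H](O[Si](C)(C)C(C)(C)C)CCCCCCCc1cc(O[Si](C(C)C)(C(C)C)C(C)C)cc(O[Si](C(C)C)(C(C)C)C(C)C)c1Br
F10 | step 10 | (S)-{2-[8-(tert-butyldimethylsilyloxy)undecyl]-4,6-bis(triisopropylsilyloxy)phenyl}lithium | CCC[C@H](O[Si](C)(C)C(C)(C)C)CCCCCCCc1cc(O[Si](C(C)C)(C(C)C)C(C)C)cc(O[Si](C(C)C)(C(C)C)C(C)C)c1[Li]
F11 | step 10 | (S)-2-[8-(tert-butyldimethylsilyloxy)undecyl]-4,6-bis(triisopropylsilyloxy)benzoic acid | CCC[C@H](O[Si](C)(C)C(C)(C)C)CCCCCCCc1cc(O[Si](C(C)C)(C(C)C)C(C)C)cc(O[Si](C(C)C)(C(C)C)C(C)C)c1C(=O)O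
F12 | step 10 | (R)-11-[3,5-bis(triisopropylsilyloxy)phenyl]undecan-4-yl 2-[(S)-8-(tert-butyldimethylsilyloxy)undecyl]-4,6-bis(triisopropylsilyloxy)benzoate | CCC[C@H](O[Si](C)(C)C(C)(C)C)CCCCCCCc1cc(O[Si](C(C)C)(C(C)C)C(C)C)cc(O[Si](C(C)C)(C(C)C)C(C)C)c1C(=O)O[C@H](CCC)CCCCCCCc1cc(O[Si](C(C)C)(C(C)C)C(C)C)cc(O[Si](C(C)C)(C(C)C)C(C)C)c1
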